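The data stem from a simulated flask with constants of no real substance; scatter was added.

The product here was a length, monomer in chains divided by chains begun, so I wrote the balance of initiator, charged at 0.00500 M in north-east.

| flask | free monomer | protic impurity | initiator | remark | time |
|---|---|---|---|---|---|
| midnight | 1 M | 0.050 M | 0.37 mol% | run made earlier |  |
| dusk | 1 M | 0.050 M | 0.74 mol% | run made earlier |  |
| north-east | 1.0 M | 0.0500 M | 0.5 mol% |  | 5.0 h |
| south-east | 1.0 M | 0.0500 M | 1 mol% |  | 5.0 h |

- midnight (time / h: monomer in chains / %): 0.250: 5.0; 0.500: 10.0; 1.00: 18.3; 2.00: 33.5; 4.00: 54.2
- dusk (time / h: monomer in chains / %): 0.250: 8.9; 0.500: 18.5; 1.00: 33.8; 2.00: 56.1; 4.00: 76.2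

(each reading ± 0.5 percentage points)

* which of the two ends with the longer chains by the average number of monomer units in a chain (chains begun, living or dead) ("neither" if they lie within 10 %) (north-east / south-east / neither)
* average number of monomer units in a chain (chains begun, living or dead) at the end, north-east
* average number of monomer units in a chain (chains begun, living or dead) at the end, south-east

- the average divides the monomer in chains by the number of chains begun, living and dead together
- what was read earlier has a scatter of 0.5 percentage points, one standard deviation
- what may be going on: free monomer + initiator -> living end + monomer in chains; free monomer + living end -> monomer in chains + living end; protic impurity + free monomer -> quenched substrate; free monomer -> uncatalysed product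
- the earlier runs do not show the number of chains; that part of a forecast is a guess

I guessed that each initiator began one chain, which the readings do not show, and took each protic impurity to remove one free monomer. North-east then had a length ceiling of 190, free monomer charged less protic impurity, per initiator charged, and south-east had one of 95.0. North-east held more initiator than the midnight run and ran longer than that run's last reading of 54.2 %, so I expected at least that reading in chains in north-east. That made a length of 108, more than the south-east ceiling.

The forecast chose north-east, with 142 against 88, reasoning that “initiation looks fast and each initiator starts one chain”. My bound gave the same choice but not those numbers.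

The flask gave north-east, with 141 against 87.1.

    free monomer + initiator → living end + monomer in chains (k = 28.0 M⁻¹ h⁻¹)
    free monomer + living end → monomer in chains + living end, rate k2*[living end]*[free monomer] (k = 60.0 M⁻¹ h⁻¹)
    protic impurity + free monomer → quenched substrate (k = 3.50 M⁻¹ h⁻¹)
    free monomer → uncatalysed product (k = 0.0260 h⁻¹)

North-east ended at 74.0 % of its ceiling and south-east at 91.7 %. An initiator loading of 0.42 mol% or 0.6 mol% moved the north-east length by 14.1, and so did a free monomer charge of 0.823 M or 1.24 M.

The neighbour flask, south-east with 0.20 M of protic impurity, had a ceiling of 80.0. Its computed length was 73.8, below that ceiling, with 3.22 % of the free monomer unreacted.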